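| flask | starting material | enzyme | remark |
|---|---|---|---|
| elm | 0.050 M | 0.017 mol% | run made earlier |
| maple | 0.050 M | 0.026 mol% | run made earlier |
| cedar | 0.10 M | 0.034 mol% | run made earlier |
| flask | 0.050 M | 0.034 mol% |  |

| run | time / min | product / % |
|---|---|---|
| elm | 0.500 | 16.5 |
| elm | 0.833 | 19.9 |
| elm | 1.33 | 24.1 |
| elm | 2.00 | 26.9 |
| elm | 3.00 | 29.8 |
| elm | 4.00 | 30.2 |
| elm | 6.00 | 32.0 |
| maple | 0.333 | 16.8 |
| maple | 1.00 | 26.0 |
| maple | 2.00 | 32.4 |
| maple | 3.00 | 33.6 |
| maple | 4.00 | 35.4 |
| maple | 5.00 | 35.9 |
| maple | 6.00 | 36.0 |
| cedar | 0.500 | 35.4 |
| cedar | 1.50 | 45.7 |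
| cedar | 3.00 | 51.2 |
| cedar | 5.00 | 51.9 |
| cedar | 6.00 | 51.9 |

(standard deviation of a reading: 0.5 percentage points)



1. apparent order in enzyme when 20 % of the starting material are converted (percent change of the rate of making product for one percent more enzyme charged)

- At the last reading, 6.00 min, elm holds 32.0 % of its charge as product at 0.017 mol% enzyme, while maple holds 36.0 % at 0.026 mol% after 6.00 min; dividing the log10 of the product ratio by the log10 of the loading ratio gives 0.277, my plateau order, the percent change of the product at the last reading for one percent more enzyme charged.
- Turning the question round, where product at one starting concentration is one function of loading times time (the normalised time axis), the rate at fixed conversion follows the loading, so the order in enzyme is one and the plateau order is zero.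
- Elm and maple pass that test early, with 16.5 % at 0.500 min against 16.8 % at 0.333 min, where loading times time matches; but at 6.00 min in elm and 4.00 min in maple, again matched, they stand 3.4 percentage points apart against a scatter of 0.5 points.
- For the flask at 0.034 mol%, I carry maple's last reading up by that order to an estimated plateau of 38.8 %, and, assuming that the starting rate follows the loading and that the rate then falls in step with the distance left to the plateau, I reckon the order at 20 % as one plus the plateau order times conversion over distance, 1.30.
- The forecast differs from my reckoning, saying 1.5 on the ground that “more enzyme means less decay”.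
- The flask gives an order of 1.2 at 0.346 min, the time at which it reaches 20 % conversion, which is below my 1.30.

    2 enzyme → spent catalyst B (k = 3000 /M/s)
    enzyme → spent catalyst A (k = 0.00860 /s)
    starting material + enzyme → product + enzyme, rate k3*[starting material]^2*[enzyme]/(1 + ([starting material]/Kh3)^2) (0.0780 M, k = 37000 /M²/s)

- At 80.0 min the flask holds 78.5 % of its catalyst as spent catalyst B and 21.5 % as spent catalyst A, and the plateau order 0.277, carried from maple to this loading, gives 38.8 % product, where the flask holds 38.6 % at 80.0 min.

The data are calculated for an exercise; the scatter is artificial.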